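The readings were generated by integration with made-up constants, and the scatter is random.

Left-handed product still to come has to come out of substrate still left, so I reckon this flask by its leftover and not by its yield.

in all of them: left-handed substrate 0.20 M; right-handed substrate 0.20 M
- Friday's: partner 3 equiv; catalyst 0.2 mol%; temperature 80 °C; the very flask that is asked about, followed so far
- Sunday's: partner 3 equiv; catalyst 0.4 mol%; temperature 65 °C; run made earlier
- flask: partner 3.00 equiv; catalyst 0.2 mol%; temperature 80 °C; time 25 min

| run | time / min | left-handed product / % | left-handed substrate / % |
|---|---|---|---|
| Friday's | 1.33 | 24.3 | 28.6 |
| Friday's | 2.00 | 30.9 | 23.3 |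
| Friday's | 3.00 | 39.6 | 16.1 |
| Friday's | 5.00 | 46.2 | 9.2 |
| Friday's | 10.0 | 55.6 | 4.8 |
| Friday's | 15.0 | 59.5 | 1.6 |
| Sunday's | 0.667 | 13.9 | 36.2 |
| Sunday's | 2.00 | 31.5 | 21.9 |
| Sunday's | 3.00 | 36.5 | 15.2 |
| Sunday's | 5.00 | 43.8 | 10.4 |
| Sunday's | 8.00 | 46.1 | 4.8 |
| Sunday's | 10.0 | 51.6 | 2.9 |

(standard deviation of a reading: 1 percentage point)

- catalyst is single-handed; left-handed substrate and right-handed substrate are mirror images of each other, charged as a racemate, each of them at the stated concentration
- left-handed product taken out counts as made
- steps thought possible: left-handed substrate <-> right-handed substrate; partner + catalyst + right-handed substrate -> catalyst + right-handed product; partner + catalyst + left-handed substrate -> catalyst + left-handed product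
- additions bring no volume worth counting

- teal: at 25 min raise the temperature by 25 K, then wait 8.0 min
- ochre: change nothing and wait 8.0 min more
- red: at 25 min add catalyst, 100 % of the amount charged, then wait 8.0 min
- amber: at 25 min add partner, 100 % of the amount charged, then wait 8.0 min
- blue: at 25 min take out 90 % of the left-handed product then present, then wait 8.0 min

- left-handed product, in percent of the left-handed substrate and right-handed substrate together first charged, at 25 min
- what to do for the largest gain in left-handed product; "none" if nothing gains more than 2 percentage points (teal / ochre / red / amber / blue / none)
- left-handed product present, with what was taken out counted in, in percent of the left-handed substrate and right-handed substrate together first charged, after teal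
- left-handed product present, with what was taken out counted in, in percent of the left-handed substrate and right-handed substrate together first charged, after red

Friday's run is the asked flask followed so far. The first clock I can read in it is the fall of left-handed substrate: from 28.6 % at 1.33 min to 1.6 % at 15.0 min it decays at 0.211 min⁻¹, a halving every 3.29 min, as read through the scatter. On the next rung, the forms cross: at 15.0 min, left-handed product plus left-handed substrate stands 11 percentage points above the half charged as left-handed, so right-handed substrate has been feeding the left-handed side. Partner, at 1.50 on both forms together, is in excess, and substrate is the limiting reagent.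

The last rung is the wait from the last reading to 25 min, which is 10.0 min or 3.04 halvings, so I reckon that in this flask c(left-handed substrate) comes down to 0.194 %. Right-handed substrate is not read; since the forms cross, I take it as equal. Doubling gives 0.388 %: this is my estimate of the headroom, both substrate forms still free at the moment of acting, the stock from which any further product has to come. It is less than the margin of 2 points, and right-handed substrate would have to stand at about ten times the left-handed to pass it. I commit to "none", and to about 61.1 % now, the last product reading plus the last left-handed substrate reading.

The forecast gives 64 % and chooses teal, with 69 % after teal and 66.5 % after red, reasoning that “Heating accelerates racemisation most and consumes the remainder”. It expects about 6 % right-handed and 1 % left-handed substrate at that time, where I expect 0.388 % of the two together.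

    left-handed substrate ⇌ right-handed substrate (k = 0.00940 s⁻¹, Ea = 103 kJ mol⁻¹)
    partner + catalyst + right-handed substrate → catalyst + right-handed product (k = 25.0 M⁻² s⁻¹, Ea = 38.0 kJ mol⁻¹)
    partner + catalyst + left-handed substrate → catalyst + left-handed product (k = 41.0 M⁻² s⁻¹, Ea = 48.0 kJ mol⁻¹)
    (constants at 80 °C)

The flask gives 59.4 %, and the answer to "best" is none: teal brings the largest gain, 0.43 points, ending at 59.8 %, and red ends at 59.8 %. At 25.0 min the headroom in this flask is 0.67 points, more than my estimate of 0.388 % and less than the margin of 2 points. The same count in the neighbouring flask kept at 55 °C, where left-handed product stands at 46.9 %, gives a headroom of 12 points.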